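All runs stem from a simulated flask for an exercise; noise was put on by code.

We follow one ratio through this flask: s, the rate constant of L + Z → Q + G divided by that of X + Z → Q + L. Both steps, as written, run in proportion to Z, so the timing of Z cancels. L then follows f, the fraction of X left: L = (f^s − f)/(1 − s).

common to all: X 0.14 M
- midnight: Z 0.42 M (in portions, 4); the very flask that is asked about, followed so far; portions every 10 min
- flask: Z 0.420 M (in portions, 4); the portions of Z follow each other after 10 min, the first at the start; time 40 min

midnight run (percent of the X charged)

| time / min | D / % | X / % | L / % | J / % | G / % |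
|---|---|---|---|---|---|
| 0.833 | 0.5 | 96.7 | 3.7 | 0 | 0 |
| 2.50 | 0.3 | 91.1 | 9.6 | 0 | 0 |
| 4.00 | 0.3 | 85.8 | 14.4 | 0.2 | 0 |
| 6.00 | 0 | 80.5 | 19.0 | 0 | 0.7 |
| 10.0 | 0 | 71.6 | 25.8 | 0 | 0.7 |
| 12.0 | 0.1 | 64.2 | 34.2 | 0 | 0.5 |

(standard deviation of a reading: 0.5 percentage points)

* the species that holds most of what was charged as X, at 40 min (G / X / D / L / J)
* the largest share itself, whichever of these holds it, in percent of the X charged

- steps under discussion: G + Z -> Q + J; J <-> D; X + Z -> Q + L; L + Z -> Q + G; 2 Z -> E

First instants: X + Z is the step we see, and G sits near the scatter. Let n, minus ln f, count the lifetimes of X spent. By 10.0 min, n is 0.334. Early on, s is about 2G divided by n squared, so the reading of G at 10.0 min, 0.7%, gives s = 0.125, the selectivity factor. The readings at 6.00 min and 12.0 min give 0.298 and 0.0509, on either side. We keep the middle one, as a rough reading.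

Middle: after the second portion, the readings of X at 10.0 min and 12.0 min put the climb of n at 0.0545 /min, faster than the earlier 0.0334 /min. Held to 40 min, the earlier pace leaves f at 26.3%, with L at 66.6%. The later pace, held from 10.0 min, leaves 13.9%, with L at 73.4%.

End: with this s the rule tops out at 74.2%, when f is 9.31%, so in our reckoning L flattens near that f. We commit to the later pace: L holds most, more than X and more than G, J and D together.

The forecast also names L, at 71%, between 59% and 80%: "L is therefore the main species".

    G + Z → Q + J (k = 0.456 /M/min)
    J ⇌ D (K = 1.76, k = 0.0106 /min)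
    X + Z → Q + L (k = 0.407 /M/min)
    L + Z → Q + G (k = 0.0530 /M/min)
    2 Z → E (k = 0.0822 /M/min)

The flask holds 73.5% as L at 40 min. X stands at 11.8%, above the 9.31% where our rule tops out, and L is still made 1.23 times as fast as it is used up, each step taken net. Put into the rule with our s, that X gives 74.0%. The neighbour charged with 0.25 M of Z ends with X at 27.1%, for which the rule gives 66.1%, and that neighbour holds 65.9% as L.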